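The plan cuts dihydrofuran ring A between its methylene C3 and the enone α-carbon C3a (1-benzofuran numbering). Because O1–C7a=C3a–C4=O in ring B is the vinylogous ester of cyclohexane-1,3-dione, while O1–C2 is a plain secondary ether, the precursor is an open 2-bromo-3-alkoxycyclohex-2-enone whose alkoxy group carries CH2Br next to the carbinol carbon. A nickel-catalysed intramolecular reductive coupling of the alkenyl and alkyl bromides forges C3–C3a and closes ring A without touching any stereocentre. The precursor arises by inserting a chelation-derived terminal epoxide into 2,3-dibromocyclohexenone; Sharpless epoxidation with a Payne shift sets the side-chain diol, and C5 is hydroxylated last.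

Key step: step 12

Numbering: ring atoms follow 1-benzofuran numbering; side-chain atoms are primed and follow the undec-9-en-2-yl numbering (C2' is the tertiary carbinol on C2, C5' and C6' carry the diol). The target is 2S,5R,2'S,5'R,6'S.

Assumption: the (+)-antipode of the camphor-derived oxaziridine in step 13 is written on the assumption that its facial preference on the ring enolate leads to 5R; if the preference is the opposite, the enantiomeric reagent is used.

Step 1
Reactants: 1 geraniol, (2E)-3,7-dimethylocta-2,6-dien-1-ol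
Product: 2 [(2S,3S)-3-methyl-3-(4-methylpent-3-en-1-yl)oxiran-2-yl]methanol
Conditions: Ti(OiPr)4 (5 mol %), L-(+)-diethyl tartrate (7 mol %), t-BuOOH, 4 Å sieves, CH2Cl2, −20 °C
Reagents that add atoms: tert-butyl hydroperoxide, CC(C)(C)OO
Why: Sharpless asymmetric epoxidation oxidises only the allylic 2,3-alkene, and L-(+)-diethyl tartrate should set both oxirane carbons as 2S,3S, the tertiary one being the later C6'.

Step 2
Reactants: 2 [(2S,3S)-3-methyl-3-(4-methylpent-3-en-1-yl)oxiran-2-yl]methanol
Product: 4 (3R,4S)-4,8-dimethylnona-1,7-diene-3,4-diol, via Payne-rearranged terminal epoxide 3 (not isolated)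
Conditions: Me3SI (4 equiv), n-BuLi (3.8 equiv), THF, −10 °C to rt; H2O
Reagents that add atoms: trimethylsulfonium iodide, C[S+](C)C.[I-]
Why: The epoxy alkoxide undergoes Payne rearrangement with inversion at the secondary oxirane carbon (which becomes the later C5' with R configuration), and the exposed terminal epoxide is opened at CH2 by dimethylsulfonium methylide, the betaine then losing Me2S by ylide-mediated elimination (one-carbon homologation of an epoxide to an allylic alcohol).

Step 3
Reactants: 4 (3R,4S)-4,8-dimethylnona-1,7-diene-3,4-diol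
Product: 5 (4R,5S)-4-ethenyl-2,2,5-trimethyl-5-(4-methylpent-3-en-1-yl)-1,3-dioxolane
Conditions: 2,2-dimethoxypropane, PPTS (cat.), CH2Cl2, rt
Reagents that add atoms: 2,2-dimethoxypropane, COC(C)(C)OC
Why: Acid-catalysed transketalisation masks the sec,tert-1,2-diol as its acetonide so that the organometallic steps become possible, with no change at either stereocentre.

Step 4
Reactants: 5 (4R,5S)-4-ethenyl-2,2,5-trimethyl-5-(4-methylpent-3-en-1-yl)-1,3-dioxolane
Product: 7 2-[(4R,5S)-2,2,5-trimethyl-5-(4-methylpent-3-en-1-yl)-1,3-dioxolan-4-yl]ethan-1-ol, via B-alkyl-9-BBN adduct 6 (not isolated)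
Conditions: 9-BBN (1.3 equiv), THF, 0 °C to rt; then NaOH, H2O2, 0 °C to rt
Reagents that add atoms: hydrogen peroxide, OO
Why: Hydroboration–oxidation, in which 9-BBN should add only to the monosubstituted alkene (the trisubstituted one is too hindered) with boron on the terminal carbon, and alkaline peroxide replaces boron by hydroxyl.

Step 5
Reactants: 7 2-[(4R,5S)-2,2,5-trimethyl-5-(4-methylpent-3-en-1-yl)-1,3-dioxolan-4-yl]ethan-1-ol
Product: 8 (4R,5S)-4-(2-bromoethyl)-2,2,5-trimethyl-5-(4-methylpent-3-en-1-yl)-1,3-dioxolane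
Conditions: CBr4, PPh3, 2,6-lutidine, CH2Cl2, 0 °C
Reagents that add atoms: tetrabromomethane, BrC(Br)(Br)Br
Why: The Appel reaction converts the primary alcohol into the bromide under buffered, near-neutral conditions that spare the acetonide and the alkene.

Step 6
Reactants: 9 methyl (2S)-oxirane-2-carboxylate
Product: 10 (2S)-N-methoxy-N-methyloxirane-2-carboxamide
Conditions: MeNH(OMe)·HCl (1.5 equiv), i-PrMgCl (3 equiv), THF, −20 °C; aq NH4Cl
Reagents that add atoms: N,O-dimethylhydroxylamine hydrochloride, CNOC.Cl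
Why: Aminolysis of the ester by the magnesium amide of N,O-dimethylhydroxylamine (Weinreb amide formation) at low temperature should leave the oxirane and its stereocentre untouched.

Step 7
Reactants: 10 (2S)-N-methoxy-N-methyloxirane-2-carboxamide
Product: 11 1-[(2S)-oxiran-2-yl]ethan-1-one
Conditions: MeMgBr (1.2 equiv), THF, −78 to 0 °C; aq NH4Cl; kept as a solution (volatile)
Reagents that add atoms: methylmagnesium bromide, C[Mg]Br
Why: Weinreb ketone synthesis, in which the chelated tetrahedral adduct stops the addition at the ketone stage and the oxirane stereocentre is not involved.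

Step 8
Reactants: 8 (4R,5S)-4-(2-bromoethyl)-2,2,5-trimethyl-5-(4-methylpent-3-en-1-yl)-1,3-dioxolane; 11 1-[(2S)-oxiran-2-yl]ethan-1-one
Product: 13 (2S)-2-[(2S)-oxiran-2-yl]-4-[(4R,5S)-2,2,5-trimethyl-5-(4-methylpent-3-en-1-yl)-1,3-dioxolan-4-yl]butan-2-ol, via alkylmagnesium bromide 12 (not isolated)
Conditions: 8, Mg (I2 cat.), THF, 40 °C; then 11, THF/Et2O, −78 °C; aq NH4Cl
Reagents that add atoms: none
Why: Grignard addition under Cram chelate control, in which magnesium bridges the carbonyl and oxirane oxygens and the alkyl group enters anti to the oxirane CH2, which should set the tertiary carbinol (later C2') as S beside the S oxirane carbon (later C2).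

Step 9
Reactants: 14 cyclohexane-1,3-dione
Product: 15 2-bromocyclohexane-1,3-dione
Conditions: NBS (1.0 equiv), CH2Cl2, 0 °C
Reagents that add atoms: N-bromosuccinimide, O=C1CCC(=O)N1Br
Why: Electrophilic bromination of the dione enol at C2, its only nucleophilic carbon.

Step 10
Reactants: 15 2-bromocyclohexane-1,3-dione
Product: 16 2,3-dibromocyclohex-2-en-1-one
Conditions: (COBr)2 (1.2 equiv), DMF (cat.), CH2Cl2, 0 °C to rt
Reagents that add atoms: oxalyl bromide, O=C(Br)C(=O)Br
Why: Vilsmeier-type activation of the vinylogous acid followed by addition–elimination of bromide gives the vinylogous acyl bromide.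

Step 11
Reactants: 13 (2S)-2-[(2S)-oxiran-2-yl]-4-[(4R,5S)-2,2,5-trimethyl-5-(4-methylpent-3-en-1-yl)-1,3-dioxolan-4-yl]butan-2-ol; 16 2,3-dibromocyclohex-2-en-1-one
Product: 17 2-bromo-3-({(2R,3S)-1-bromo-3-hydroxy-3-methyl-5-[(4R,5S)-2,2,5-trimethyl-5-(4-methylpent-3-en-1-yl)-1,3-dioxolan-4-yl]pentan-2-yl}oxy)cyclohex-2-en-1-one
Conditions: 16 (1.1 equiv), n-Bu4NBr (10 mol %), MeCN, 60 °C
Reagents that add atoms: none
Why: Proposed new method: bromide opens the oxirane at its unhindered CH2 (helped by hydrogen bonding from the neighbouring tertiary hydroxyl) and the secondary bromohydrin alkoxide is trapped by addition–elimination at C3 of the vinylogous acyl bromide 16, which releases bromide to carry the chain; the closest known reaction type is the ammonium-halide-catalysed addition of acyl halides to epoxides giving 2-haloalkyl esters, and since the C–O bond at the stereocentre is never broken its configuration is retained (the descriptor changes to R only because CH2Br now outranks the carbinol carbon).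

Step 12
Reactants: 17 2-bromo-3-({(2R,3S)-1-bromo-3-hydroxy-3-methyl-5-[(4R,5S)-2,2,5-trimethyl-5-(4-methylpent-3-en-1-yl)-1,3-dioxolan-4-yl]pentan-2-yl}oxy)cyclohex-2-en-1-one
Product: 18 (2S)-2-{(2S)-2-hydroxy-4-[(4R,5S)-2,2,5-trimethyl-5-(4-methylpent-3-en-1-yl)-1,3-dioxolan-4-yl]butan-2-yl}-2,3,6,7-tetrahydro-1-benzofuran-4(5H)-one
Conditions: NiBr2(dme) (10 mol %), 4,4'-di-tert-butyl-2,2'-bipyridine (10 mol %), Mn powder (3 equiv), NaI (0.5 equiv), DMA, 40 °C, 0.02 M
Reagents that add atoms: none
Why: Zerovalent nickel (from NiBr2(dme) and Mn) inserts into the electron-poor alkenyl C3a–Br bond, a low-valent nickel species abstracts halogen from the primary CH2Br (as the iodide formed in situ) to give the C3 radical, and this radical is captured in the same molecule by the alkenylnickel to a six-membered nickelacycle (Ni, C3, C2, O1, C7a, C3a) of trivalent nickel that reductively eliminates the C3–C3a bond. The closest known reaction type is the nickel-catalysed reductive cross-electrophile coupling of alkenyl bromides with primary alkyl bromides, run here intramolecularly. Ring A is closed in a formal 5-exo-tet sense at C3 by the in-plane sp2 orbital of C3a, which avoids the 5-endo geometry that attack by the enol-ether π system would need. No stereocentre is created, since C2 and the three side-chain centres are spectators and the C2–O1 bond is never broken. The step needs cross-coupling over homo-coupling, no hydrodehalogenation and no β-elimination of O1 from a C3–metal species; the 1,5-relation of the two C–Br bonds, the faster oxidative addition of the alkenyl bromide, radical activation of the alkyl halide with Mn as reductant, and high dilution should secure this.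

Step 13
Reactants: 18 (2S)-2-{(2S)-2-hydroxy-4-[(4R,5S)-2,2,5-trimethyl-5-(4-methylpent-3-en-1-yl)-1,3-dioxolan-4-yl]butan-2-yl}-2,3,6,7-tetrahydro-1-benzofuran-4(5H)-one
Product: 20 (2S,5R)-5-hydroxy-2-{(2S)-2-hydroxy-4-[(4R,5S)-2,2,5-trimethyl-5-(4-methylpent-3-en-1-yl)-1,3-dioxolan-4-yl]butan-2-yl}-2,3,6,7-tetrahydro-1-benzofuran-4(5H)-one, via dilithium alkoxide dienolate 19 (not isolated)
Conditions: LiN(iPr)2 (2.3 equiv), THF, −78 °C; (+)-(camphorsulfonyl)oxaziridine (1.4 equiv), −78 to −40 °C; aq NH4Cl
Reagents that add atoms: (1S)-(+)-(10-camphorsulfonyl)oxaziridine, CC1(C)[C@@H]2CC[C@]13CS(=O)(=O)N4O[C@@]34C2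
Why: After the tertiary hydroxyl, kinetic deprotonation of the vinylogous ester occurs at the α' carbon C5, and the cross-conjugated lithium enolate is hydroxylated by the chiral N-sulfonyloxaziridine (Davis oxidation), whose camphor framework should control the face of oxygen transfer and set C5 as R.

Step 14
Reactants: 20 (2S,5R)-5-hydroxy-2-{(2S)-2-hydroxy-4-[(4R,5S)-2,2,5-trimethyl-5-(4-methylpent-3-en-1-yl)-1,3-dioxolan-4-yl]butan-2-yl}-2,3,6,7-tetrahydro-1-benzofuran-4(5H)-one
Product: 21 (2S,5R)-5-hydroxy-2-[(2S,5R,6S)-2,5,6-trihydroxy-6,10-dimethylundec-9-en-2-yl]-2,3,6,7-tetrahydro-1-benzofuran-4(5H)-one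
Conditions: AcOH/THF/H2O (3:1:1), 40 °C
Reagents that add atoms: none
Why: Mild aqueous acid hydrolyses the acetonide to the 5',6'-diol and should leave the vinylogous ester, the α-hydroxy ketone, the tertiary alcohols and the trisubstituted alkene intact, giving the target.

Compound list

1 | geraniol, (2E)-3,7-dimethylocta-2,6-dien-1-ol | CC(C)=CCC/C(C)=C/CO | starting material
2 | [(2S,3S)-3-methyl-3-(4-methylpent-3-en-1-yl)oxiran-2-yl]methanol | CC(C)=CCC[C@]1(C)O[C@H]1CO | intermediate
3 | (2S)-6-methyl-2-[(2R)-oxiran-2-yl]hept-5-en-2-ol (present as its lithium alkoxide, not isolated) | CC(C)=CCC[C@](C)(O)[C@H]1CO1 | intermediate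
4 | (3R,4S)-4,8-dimethylnona-1,7-diene-3,4-diol | CC(C)=CCC[C@](C)(O)[C@H](O)C=C | intermediate
5 | (4R,5S)-4-ethenyl-2,2,5-trimethyl-5-(4-methylpent-3-en-1-yl)-1,3-dioxolane | CC(C)=CCC[C@]1(C)OC(C)(C)O[C@@H]1C=C | intermediate
6 | 9-{2-[(4R,5S)-2,2,5-trimethyl-5-(4-methylpent-3-en-1-yl)-1,3-dioxolan-4-yl]ethyl}-9-borabicyclo[3.3.1]nonane (not isolated) | CC(C)=CCC[C@]1(C)OC(C)(C)O[C@@H]1CCB1C2CCCC1CCC2 | intermediate
7 | 2-[(4R,5S)-2,2,5-trimethyl-5-(4-methylpent-3-en-1-yl)-1,3-dioxolan-4-yl]ethan-1-ol | CC(C)=CCC[C@]1(C)OC(C)(C)O[C@@H]1CCO | intermediate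
8 | (4R,5S)-4-(2-bromoethyl)-2,2,5-trimethyl-5-(4-methylpent-3-en-1-yl)-1,3-dioxolane | CC(C)=CCC[C@]1(C)OC(C)(C)O[C@@H]1CCBr | intermediate
9 | methyl (2S)-oxirane-2-carboxylate | COC(=O)[C@@H]1CO1 | starting material
10 | (2S)-N-methoxy-N-methyloxirane-2-carboxamide | CON(C)C(=O)[C@@H]1CO1 | intermediate
11 | 1-[(2S)-oxiran-2-yl]ethan-1-one | CC(=O)[C@@H]1CO1 | intermediate
12 | {2-[(4R,5S)-2,2,5-trimethyl-5-(4-methylpent-3-en-1-yl)-1,3-dioxolan-4-yl]ethyl}magnesium bromide (not isolated) | CC(C)=CCC[C@]1(C)OC(C)(C)O[C@@H]1CC[Mg]Br | intermediate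
13 | (2S)-2-[(2S)-oxiran-2-yl]-4-[(4R,5S)-2,2,5-trimethyl-5-(4-methylpent-3-en-1-yl)-1,3-dioxolan-4-yl]butan-2-ol | CC(C)=CCC[C@]1(C)OC(C)(C)O[C@@H]1CC[C@](C)(O)[C@@H]1CO1 | intermediate
14 | cyclohexane-1,3-dione | O=C1CCCC(=O)C1 | starting material
15 | 2-bromocyclohexane-1,3-dione | O=C1CCCC(=O)C1Br | intermediate
16 | 2,3-dibromocyclohex-2-en-1-one | O=C1CCCC(Br)=C1Br | intermediate
17 | 2-bromo-3-({(2R,3S)-1-bromo-3-hydroxy-3-methyl-5-[(4R,5S)-2,2,5-trimethyl-5-(4-methylpent-3-en-1-yl)-1,3-dioxolan-4-yl]pentan-2-yl}oxy)cyclohex-2-en-1-one | CC(C)=CCC[C@]1(C)OC(C)(C)O[C@@H]1CC[C@](C)(O)[C@H](CBr)OC1=C(Br)C(=O)CCC1 | intermediate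
18 | (2S)-2-{(2S)-2-hydroxy-4-[(4R,5S)-2,2,5-trimethyl-5-(4-methylpent-3-en-1-yl)-1,3-dioxolan-4-yl]butan-2-yl}-2,3,6,7-tetrahydro-1-benzofuran-4(5H)-one | CC(C)=CCC[C@]1(C)OC(C)(C)O[C@@H]1CC[C@](C)(O)[C@@H]1CC2=C(CCCC2=O)O1 | intermediate
19 | dilithium derivative of 18: lithium alkoxide at the tertiary hydroxyl and lithium C4-enolate with the C4=C5 double bond (not isolated) | CC(C)=CCC[C@]1(C)OC(C)(C)O[C@@H]1CC[C@](C)(O[Li])[C@@H]1CC2=C(CCC=C2O[Li])O1 | intermediate
20 | (2S,5R)-5-hydroxy-2-{(2S)-2-hydroxy-4-[(4R,5S)-2,2,5-trimethyl-5-(4-methylpent-3-en-1-yl)-1,3-dioxolan-4-yl]butan-2-yl}-2,3,6,7-tetrahydro-1-benzofuran-4(5H)-one | CC(C)=CCC[C@]1(C)OC(C)(C)O[C@@H]1CC[C@](C)(O)[C@@H]1CC2=C(CC[C@@H](O)C2=O)O1 | intermediate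
21 | (2S,5R)-5-hydroxy-2-[(2S,5R,6S)-2,5,6-trihydroxy-6,10-dimethylundec-9-en-2-yl]-2,3,6,7-tetrahydro-1-benzofuran-4(5H)-one | CC(C)=CCC[C@](C)(O)[C@H](O)CC[C@](C)(O)[C@@H]1CC2=C(CC[C@@H](O)C2=O)O1 | target

Total step count: 14. Longest linear sequence: 10 steps (1, 2, 3, 4, 5, 8, 11, 12, 13, 14).

Steps most likely to fail

Step 11 (proposed new method). The bromohydrin alkoxide may be captured too slowly by 16, so that the epoxide only equilibrates with it. The vinylogous acyl group may also migrate to the tertiary oxygen. The fallback uses known chemistry and sets out from 13. Opening with MgBr2·OEt2 in Et2O at 0 °C (bromide at the unhindered CH2, aqueous work-up) should give the bromohydrin (2R,3S)-1-bromo-3-methyl-5-[(4R,5S)-2,2,5-trimethyl-5-(4-methylpent-3-en-1-yl)-1,3-dioxolan-4-yl]pentane-2,3-diol F1. F1 is then condensed at its secondary hydroxyl with 2-bromocyclohexane-1,3-dione 15 (PPTS cat., benzene, azeotropic removal of water), the classical acid-catalysed enol-ether formation of cyclic 1,3-diones. The route is rejoined at 17.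

Step 12 (key step). The two C–Br bonds may be reduced without coupling, or O1 may be lost by β-elimination from a C3–metal species (nickel or manganese), which would cleave the ether again. The fallback sets out from 17 and is an anionic Parham cyclisation in place of the reductive nickel coupling. LiN(SiMe3)2 (THF, −78 °C) masks the hydroxyl and the ketone as alkoxide and C5 enolate, and t-BuLi at −100 °C exchanges the alkenyl bromide. On warming, the resulting C3a-lithiated dilithium alkoxide enolate of 17 F2 should displace the primary bromide (5-exo-tet attack by the σ-alkenyl anion). The species formed is 19 itself, so the route is rejoined at 19 and the oxaziridine of step 13 can be added to the same flask.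

Step 13. Oxygen transfer to the ring enolate may show poor facial selectivity, leaving the 5R and 5S alcohols as remote diastereomers that are hard to separate. The fallback sets out from 18 and replaces reagent control by a stereoconvergent, catalyst-controlled reduction. Non-selective hydroxylation (LiN(iPr)2, then MoO5·pyridine·HMPA) should give 20 together with its epimer (2S,5S)-5-hydroxy-2-{(2S)-2-hydroxy-4-[(4R,5S)-2,2,5-trimethyl-5-(4-methylpent-3-en-1-yl)-1,3-dioxolan-4-yl]butan-2-yl}-2,3,6,7-tetrahydro-1-benzofuran-4(5H)-one F3. The mixture is oxidised with Dess–Martin periodinane to (2S)-2-{(2S)-2-hydroxy-4-[(4R,5S)-2,2,5-trimethyl-5-(4-methylpent-3-en-1-yl)-1,3-dioxolan-4-yl]butan-2-yl}-2,3,6,7-tetrahydro-1-benzofuran-4,5-dione F4. The C5 carbonyl, more electrophilic than the vinylogous ester carbonyl C4, is then reduced by Noyori transfer hydrogenation (RuCl(p-cymene)(TsDPEN), ligand antipode chosen to give 5R, HCO2H/Et3N). Both epimers are thereby funnelled into 20, where the route is rejoined.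

Further compounds

F1 | step 11 | (2R,3S)-1-bromo-3-methyl-5-[(4R,5S)-2,2,5-trimethyl-5-(4-methylpent-3-en-1-yl)-1,3-dioxolan-4-yl]pentane-2,3-diol | CC(C)=CCC[C@]1(C)OC(C)(C)O[C@@H]1CC[C@](C)(O)[C@@H](O)CBr
F2 | step 12 | C3a-lithiated dilithium alkoxide enolate of 17 (tertiary lithium alkoxide, lithium C5 enolate, lithium on the former C–Br alkenyl carbon) | CC(C)=CCC[C@]1(C)OC(C)(C)O[C@@H]1CC[C@](C)(O[Li])[C@H](CBr)OC1=C([Li])C(O[Li])=CCC1
F3 | step 13 | (2S,5S)-5-hydroxy-2-{(2S)-2-hydroxy-4-[(4R,5S)-2,2,5-trimethyl-5-(4-methylpent-3-en-1-yl)-1,3-dioxolan-4-yl]butan-2-yl}-2,3,6,7-tetrahydro-1-benzofuran-4(5H)-one | CC(C)=CCC[C@]1(C)OC(C)(C)O[C@@H]1CC[C@](C)(O)[C@@H]1CC2=C(CC[C@H](O)C2=O)O1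
F4 | step 13 | (2S)-2-{(2S)-2-hydroxy-4-[(4R,5S)-2,2,5-trimethyl-5-(4-methylpent-3-en-1-yl)-1,3-dioxolan-4-yl]butan-2-yl}-2,3,6,7-tetrahydro-1-benzofuran-4,5-dione | CC(C)=CCC[C@]1(C)OC(C)(C)O[C@@H]1CC[C@](C)(O)[C@@H]1CC2=C(CCC(=O)C2=O)O1
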